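## Retrosynthetic overview

1. Numbering of the bicyclo[2.2.2]oct-5-ene core: C1 and C4 bridgeheads, C2 (CO2H), C3 (aryl), C5=C6 (side chain on C6), C7=O next to C4, C8=O next to C1. The target comes from global deallylation and opening of a ketal γ-lactone C2–C(=O)–O–C8(OMe), which masks the C2 acid and the C8 ketone at once; the side chain comes from a Horner–Wadsworth–Emmons olefination at a C6 aldehyde with an (R)-danshensu phosphonoacetate.
2. The lactone-bridged bicycle comes from an intramolecular Diels–Alder reaction (new bonds C1–C2 and C3–C4) of an (R)-6-acyloxy-6-methoxycyclohexa-2,4-dienone. That dienone comes from vanillin and protected caffeic acid, joined by an acyloxylative dearomatization in which a chiral λ3-iodane carries the caffeate as its ligand.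
3. Enabling feature: the C2 carboxyl is syn to the C7–C8 bridge and 1,3 to the C8 carbonyl, so C8=O plus CO2H is the open form of a five-membered acyloxy ketal. Ring C4–C5=C6–C1–C8–C7 with its vicinal dione is a dearomatized vanillin ring, so the caffeic acid can be ketal oxygen, tether and dienophile at once.
4. Ring order: the vanillin ring is bought. One cascade then closes the temporary ketal lactone and the cyclohexene ring C1–C2–C3–C4–C5=C6, which completes the bicyclo[2.2.2]octene and is the last ring of the skeleton. The lactone is opened again in step 9.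

Key step: step 5

Assumption: sodium (R)-danshensu and the C2-symmetric lactamide iodoarene of step 3 are taken as purchasable, and the (R,R)-iodoarene is assumed to induce the (R)-ketal in step 5; if the sense proves opposite, its (S,S)-antipode is used in the same way.

Remark: the target is written as the open keto acid of the given SMILES; a ring–chain equilibrium with the C8 lactol would not change the route.

## Route

Step 1
Reactants: 1 caffeic acid
Product: 2 allyl (E)-3-[3,4-bis(allyloxy)phenyl]prop-2-enoate
Conditions: allyl bromide (3.6 equiv), K2CO3 (4 equiv), DMF, 25 → 50 °C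
Reagents that add atoms: allyl bromide, C=CCBr
Why: Williamson O-allylation of both phenols and SN2 esterification of the carboxylate are standard for caffeic acid, and allyl is used throughout so that every protecting group falls in one neutral step at the end.

Step 2
Reactants: 2 allyl (E)-3-[3,4-bis(allyloxy)phenyl]prop-2-enoate
Product: 3 (E)-3-[3,4-bis(allyloxy)phenyl]prop-2-enoic acid
Conditions: LiOH·H2O (3 equiv), THF/MeOH/H2O, 40 °C; then 1 M HCl
Reagents that add atoms: LiOH (lithium hydroxide), [Li+].[OH-]
Why: Saponification of the allyl ester by acyl substitution leaves the aryl allyl ethers and the E-alkene untouched.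

Step 3
Reactants: 4 (R,R)-2-iodo-1,3-bis[1-(mesitylcarbamoyl)ethoxy]benzene
Product: 5 (R,R)-2-(diacetoxy-λ3-iodanyl)-1,3-bis[1-(mesitylcarbamoyl)ethoxy]benzene
Conditions: AcOOH (35% in AcOH, 2 equiv), AcOH, 25–30 °C; evaporation, trituration with Et2O/hexane
Reagents that add atoms: peracetic acid, CC(=O)OO; acetic acid, CC(=O)O
Why: Oxidation of an aryl iodide by a peracid in acetic acid is the standard entry to (diacetoxyiodo)arenes, and the lactamide stereocentres are not involved.

Step 4
Reactants: 5 (R,R)-2-(diacetoxy-λ3-iodanyl)-1,3-bis[1-(mesitylcarbamoyl)ethoxy]benzene; 3 (E)-3-[3,4-bis(allyloxy)phenyl]prop-2-enoic acid (2.05 equiv)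
Product: 6 chiral bis(acyloxy)-λ3-iodane (5 with both acetates replaced by the carboxylate of 3)
Conditions: PhCl, 45 °C, reduced pressure (AcOH distilled off as it forms), repeated twice; used crude
Reagents that add atoms: none
Why: Carboxylate ligand exchange on a (diacetoxyiodo)arene is an equilibrium that is pulled to the bis(acyloxy) compound by evaporating the more volatile acetic acid, the usual preparation of [bis(acyloxy)iodo]arenes.

Step 5
Reactants: 7 vanillin; 6 chiral bis(acyloxy)-λ3-iodane
Product: 10 ketal lactone aldehyde (C2-to-C8 lactone-bridged 6-formyl-8-methoxy-7-oxobicyclo[2.2.2]oct-5-ene; full name in the compound list), via aryloxy-λ3-iodane 8 (not isolated), via (R)-acyloxy-methoxy-dienone 9 (not isolated)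
Conditions: 6 (1.1 equiv), 4 Å MS, CH2Cl2, −40 → 0 °C; then PhMe, 80 °C
Reagents that add atoms: none
Why: Proposed new method: phenol 7 should displace one carboxylate on trivalent iodine to give 8, whose remaining caffeate ligand, held by N–H···O hydrogen bonds to the two lactamide arms, is passed inside this C2-symmetric pocket to the methoxy-bearing ortho carbon (ring carbon 3 of vanillin, the future C8) as iodoarene 4 leaves, so that the reagent sets the ketal carbon of 9; the closest known reactions are the enantioselective dearomatizing spirolactonization of phenols by chiral aryl-λ3-iodanes (there the carboxylate is tethered to the phenol, here it is a ligand on iodine) and the racemic Wessely-type acyloxylation of phenols with an unsaturated acid followed by intramolecular Diels–Alder reaction. Dienone 9 should then close two rings in one concerted, suprafacial [4+2] cycloaddition: the cyclohexene ring C1–C2–C3–C4–C5=C6 through the new bonds C1–C2 and C3–C4, which completes the bicyclo[2.2.2]octene, and the five-membered ketal lactone C8–O–C(=O)–C2–C1 as the fused mode that a three-atom tether imposes. The ketal carbon carries the tether on one face and so fixes C1 and C4; membership of the lactone ring holds the C2 carbonyl syn to the C7–C8 bridge; the E geometry of the dienophile is transferred suprafacially and puts the C3 aryl trans to it, over C5=C6. The step needs C–O bond formation at ring carbon 3 of vanillin and not at carbons 5 or 1 (the methoxy group stabilizes positive charge at carbon 3 and the formyl group blocks and deactivates carbon 1), one enantioface in that transfer (reagent), the regiochemistry acyl carbon to C2 (tether, matched by the polarity of the styrenyl α-carbon and the electrophilic dienone terminus), and cycloaddition faster than acyl migration or dimerization (intramolecularity, and the formyl-bearing carbon lies on the double bond through which such dienones dimerize).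

Step 6
Reactants: 11 sodium (R)-3-(3,4-dihydroxyphenyl)-2-hydroxypropanoate (sodium (R)-danshensu)
Product: 12 allyl (R)-3-[3,4-bis(allyloxy)phenyl]-2-hydroxypropanoate
Conditions: allyl bromide (3.3 equiv), K2CO3 (2.5 equiv), DMF, 25 °C
Reagents that add atoms: allyl bromide, C=CCBr
Why: K2CO3 ionizes only the carboxylate and the two phenols, so allyl bromide alkylates these and leaves the secondary alcohol free; the stereocentre comes from the chiral pool and is not touched.

Step 7
Reactants: 12 allyl (R)-3-[3,4-bis(allyloxy)phenyl]-2-hydroxypropanoate; 13 2-(diethoxyphosphoryl)acetic acid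
Product: 14 allyl (R)-3-[3,4-bis(allyloxy)phenyl]-2-[2-(diethoxyphosphoryl)acetoxy]propanoate
Conditions: EDC·HCl (1.3 equiv), DMAP (0.1 equiv), CH2Cl2, 0 → 25 °C
Reagents that add atoms: none
Why: Steglich esterification acylates the hydroxyl group without breaking the C–O bond of the stereocentre (retention) and gives the phosphonoacetate needed for the olefination.

Step 8
Reactants: 10 ketal lactone aldehyde; 14 allyl (R)-3-[3,4-bis(allyloxy)phenyl]-2-[2-(diethoxyphosphoryl)acetoxy]propanoate
Product: 15 ketal lactone dienoate (10 with the formyl group converted to the (E)-CH=CH–C(=O)O ester of 12)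
Conditions: LiCl (1.5 equiv), iPr2NEt (1.3 equiv), MeCN, 0 → 25 °C
Reagents that add atoms: none
Why: Horner–Wadsworth–Emmons olefination with a stabilized phosphonate under mild LiCl/amine conditions should be selective for the aldehyde over the hindered C7 ketone and the lactone and gives the E-enoate; since 14 is enantiopure, any enantiomeric impurity from step 5 becomes a diastereomer that can be removed here.

Step 9
Reactants: 15 ketal lactone dienoate
Product: 17 penta-allyl dione acid (the target with four aryl allyl ethers and the danshensu allyl ester), via methyl hemiketal 16 (not isolated)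
Conditions: LiOH·H2O (1.15 equiv), THF/H2O 3:1, 0 °C, short reaction time; then 0.5 M HCl to pH 3
Reagents that add atoms: LiOH (lithium hydroxide), [Li+].[OH-]
Why: Hydroxide should attack the lactone carbonyl, much the most electrophilic acyl group (a strained γ-lactone whose leaving group is a hemiketal oxygen beside a ketone), and hemiketal 16 then expels methanol, so that the C2 acid and the C8 ketone are unmasked together by acyl substitution and not by ionization of a ketal beside a carbonyl; the bridgeheads cannot enolize and no stereocentre is touched.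

Step 10
Reactants: 17 penta-allyl dione acid
Product: 18 yunnaneic acid C
Conditions: Pd(PPh3)4 (15 mol%), PhNHMe (15 equiv), degassed THF, 25 °C, dark; dilute aq. HCl wash, reversed-phase HPLC
Reagents that add atoms: none
Why: Zerovalent palladium ionizes the allyl ester and the four aryl allyl ethers to π-allyl complexes that are captured by the weakly basic N-methylaniline (Tsuji–Trost deallylation), a neutral deprotection that should spare the dione, the enoate ester and the catechols.

## Compound list

1 | caffeic acid, (E)-3-(3,4-dihydroxyphenyl)prop-2-enoic acid | O=C(O)/C=C/c1ccc(O)c(O)c1 | starting material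
2 | allyl (E)-3-[3,4-bis(allyloxy)phenyl]prop-2-enoate | C=CCOC(=O)/C=C/c1ccc(OCC=C)c(OCC=C)c1 | intermediate
3 | (E)-3-[3,4-bis(allyloxy)phenyl]prop-2-enoic acid | OC(=O)/C=C/c1ccc(OCC=C)c(OCC=C)c1 | intermediate
4 | (R,R)-2-iodo-1,3-bis[1-(mesitylcarbamoyl)ethoxy]benzene, i.e. (2R,2'R)-2,2'-[(2-iodo-1,3-phenylene)bis(oxy)]bis[N-(2,4,6-trimethylphenyl)propanamide] | C[C@@H](Oc1cccc(O[C@H](C)C(=O)Nc2c(C)cc(C)cc2C)c1I)C(=O)Nc1c(C)cc(C)cc1C | starting material
5 | (R,R)-2-(diacetoxy-λ3-iodanyl)-1,3-bis[1-(mesitylcarbamoyl)ethoxy]benzene | C[C@@H](Oc1cccc(O[C@H](C)C(=O)Nc2c(C)cc(C)cc2C)c1I(OC(C)=O)OC(C)=O)C(=O)Nc1c(C)cc(C)cc1C | intermediate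
6 | chiral bis(acyloxy)-λ3-iodane: 5 with both acetate ligands replaced by (E)-3-[3,4-bis(allyloxy)phenyl]prop-2-enoate | C[C@@H](Oc1cccc(O[C@H](C)C(=O)Nc2c(C)cc(C)cc2C)c1I(OC(=O)/C=C/c1ccc(OCC=C)c(OCC=C)c1)OC(=O)/C=C/c1ccc(OCC=C)c(OCC=C)c1)C(=O)Nc1c(C)cc(C)cc1C | intermediate
7 | vanillin, 4-hydroxy-3-methoxybenzaldehyde | O=Cc1ccc(O)c(OC)c1 | starting material
8 | aryloxy(acyloxy)-λ3-iodane: iodine of 4 bearing one 4-formyl-2-methoxyphenoxide and one (E)-3-[3,4-bis(allyloxy)phenyl]prop-2-enoate ligand | C[C@@H](Oc1cccc(O[C@H](C)C(=O)Nc2c(C)cc(C)cc2C)c1I(Oc1ccc(C=O)cc1OC)OC(=O)/C=C/c1ccc(OCC=C)c(OCC=C)c1)C(=O)Nc1c(C)cc(C)cc1C | intermediate (not isolated)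
9 | (R)-3-formyl-1-methoxy-6-oxocyclohexa-2,4-dien-1-yl (E)-3-[3,4-bis(allyloxy)phenyl]prop-2-enoate | O=CC1=C[C@@](OC)(OC(=O)/C=C/c2ccc(OCC=C)c(OCC=C)c2)C(=O)C=C1 | intermediate (not isolated)
10 | ketal lactone aldehyde: (1R,2R,3S,4R,8R)-3-[3,4-bis(allyloxy)phenyl]-6-formyl-8-methoxy-7-oxobicyclo[2.2.2]oct-5-ene-2-carboxylic acid closed as the γ-lactone onto the C8 oxygen (lactone on the C2 side of C8, methoxy toward C5=C6, aryl toward C5=C6) | O=CC1=C[C@H]2C(=O)[C@@]3(OC)[C@@H]1[C@H](C(=O)O3)[C@H]2c1ccc(OCC=C)c(OCC=C)c1 | intermediate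
11 | sodium (R)-3-(3,4-dihydroxyphenyl)-2-hydroxypropanoate (sodium (R)-danshensu) | [Na+].[O-]C(=O)[C@H](O)Cc1ccc(O)c(O)c1 | starting material
12 | allyl (R)-3-[3,4-bis(allyloxy)phenyl]-2-hydroxypropanoate | C=CCOC(=O)[C@H](O)Cc1ccc(OCC=C)c(OCC=C)c1 | intermediate
13 | 2-(diethoxyphosphoryl)acetic acid | CCOP(=O)(OCC)CC(=O)O | starting material
14 | allyl (R)-3-[3,4-bis(allyloxy)phenyl]-2-[2-(diethoxyphosphoryl)acetoxy]propanoate | C=CCOC(=O)[C@H](OC(=O)CP(=O)(OCC)OCC)Cc1ccc(OCC=C)c(OCC=C)c1 | intermediate
15 | ketal lactone dienoate: 10 in which the C6 formyl group is replaced by (E)-CH=CH–C(=O)O–, esterified to the (R)-carbinol of 12; core (1R,2R,3S,4R,8R) | C=CCOC(=O)[C@H](OC(=O)/C=C/C1=C[C@H]2C(=O)[C@@]3(OC)[C@@H]1[C@H](C(=O)O3)[C@H]2c1ccc(OCC=C)c(OCC=C)c1)Cc1ccc(OCC=C)c(OCC=C)c1 | intermediate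
16 | methyl hemiketal: 15 with the lactone opened to the free C2 carboxylic acid and C8 bearing OH (in place of the lactone oxygen) and OMe | C=CCOC(=O)[C@H](OC(=O)/C=C/C1=C[C@H]2C(=O)[C@@](O)(OC)[C@@H]1[C@H](C(=O)O)[C@H]2c1ccc(OCC=C)c(OCC=C)c1)Cc1ccc(OCC=C)c(OCC=C)c1 | intermediate (not isolated)
17 | penta-allyl dione acid: (1R,2R,3S,4R)-3-[3,4-bis(allyloxy)phenyl]-6-[(E)-3-{[(R)-1-(allyloxy)-3-(3,4-bis(allyloxy)phenyl)-1-oxopropan-2-yl]oxy}-3-oxoprop-1-enyl]-7,8-dioxobicyclo[2.2.2]oct-5-ene-2-carboxylic acid | C=CCOC(=O)[C@H](OC(=O)/C=C/C1=C[C@H]2C(=O)C(=O)[C@@H]1[C@H](C(=O)O)[C@H]2c1ccc(OCC=C)c(OCC=C)c1)Cc1ccc(OCC=C)c(OCC=C)c1 | intermediate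
18 | yunnaneic acid C: (1R,2R,3S,4R)-6-[(E)-3-{[(R)-1-carboxy-2-(3,4-dihydroxyphenyl)ethyl]oxy}-3-oxoprop-1-enyl]-3-(3,4-dihydroxyphenyl)-7,8-dioxobicyclo[2.2.2]oct-5-ene-2-carboxylic acid (carboxyl syn to the dione bridge, aryl syn to C5=C6) | O=C(/C=C/C1=C[C@H]2C(=O)C(=O)[C@@H]1[C@H](C(=O)O)[C@H]2c1ccc(O)c(O)c1)O[C@H](Cc1ccc(O)c(O)c1)C(=O)O | target

## Step count and risks

Total step count: 10. Longest linear sequence: 7 steps (1, 2, 4, 5, 8, 9, 10).

**Step 5 (bears the label).** What may go wrong: poor enantioface control in the carboxylate transfer, for instance through a free phenoxenium/carboxylate ion pair that escapes the chiral pocket. Fallback by resolution instead of asymmetric induction, setting out from 7 and 3 and returning at 15. PhI(OAc)2 and 3 (2 equiv) are converted by the ligand exchange of step 4 into the achiral [bis(acyloxy)iodo]benzene F1. F1 and 7 in CH2Cl2, then toluene at 80 °C, run the known Wessely-type acyloxylation and intramolecular Diels–Alder sequence through aryloxy(acyloxy)iodobenzene F2 to the racemic dienone (9 and its enantiomer, the (S)-dienone F3) and on to the racemic lactone aldehyde (10 and its enantiomer F4). Olefination of the racemate with enantiopure 14 under the conditions of step 8 should give 15 together with the diastereomer F5 (opposite configuration at all five stereocentres of the tricyclic core). The two are to be separated by chromatography on silica or preparative HPLC, and the route is rejoined at 15.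

**Step 9.** What may go wrong: competing saponification of the side-chain ester links, or a benzilic acid-type rearrangement of the freed dione under hydroxide. Fallback by alcoholysis instead of hydrolysis, setting out from 15 and returning at 18. In allyl alcohol as solvent with DMAP (0.2 equiv) at 25 °C, nucleophilic catalysis should pass the activated lactone acyl group to allyl alcohol. Ordinary esters are not touched, and exchange at the existing allyl ester is degenerate. The hemiketal allyl ester F6 loses methanol to give the hexa-allyl dione ester F7. F7 is deallylated under the conditions of step 10, now with six allyl groups, to give 18.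

**Step 10.** What may go wrong: condensation of the amine scavenger with the strained 1,2-dione, or incomplete cleavage of five allyl groups with C-allylation of the freed catechols. Fallback by reversing the order of unmasking, setting out from 15 and returning at 18. The deallylation with Pd(PPh3)4 and N-methylaniline is run on 15, where the dione is still masked, to give the fully deallylated ketal lactone F8. The lactone of F8 is then opened in degassed Na2CO3/NaHCO3 buffer (pH about 9) with MeCN under argon at 0 → 25 °C, through the methyl hemiketal F9 and loss of methanol, followed by acidification to pH 3. The side-chain ester is then flanked by a carboxylate and should be shielded from hydroxide.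

Further compounds
F1 | step 5 | [bis(acyloxy)iodo]benzene, iodobenzene bis[(E)-3-(3,4-bis(allyloxy)phenyl)prop-2-enoate] | O=C(/C=C/c1ccc(OCC=C)c(OCC=C)c1)OI(OC(=O)/C=C/c1ccc(OCC=C)c(OCC=C)c1)c1ccccc1
F2 | step 5 | aryloxy(acyloxy)iodobenzene: phenyl-λ3-iodane bearing 4-formyl-2-methoxyphenoxide and one (E)-3-[3,4-bis(allyloxy)phenyl]prop-2-enoate | O=Cc1ccc(OI(OC(=O)/C=C/c2ccc(OCC=C)c(OCC=C)c2)c2ccccc2)c(OC)c1
F3 | step 5 | (S)-3-formyl-1-methoxy-6-oxocyclohexa-2,4-dien-1-yl (E)-3-[3,4-bis(allyloxy)phenyl]prop-2-enoate (enantiomer of 9) | O=CC1=C[C@](OC)(OC(=O)/C=C/c2ccc(OCC=C)c(OCC=C)c2)C(=O)C=C1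
F4 | step 5 | (1S,2S,3R,4S,8S)-ketal lactone aldehyde (enantiomer of 10) | O=CC1=C[C@@H]2C(=O)[C@]3(OC)[C@H]1[C@@H](C(=O)O3)[C@@H]2c1ccc(OCC=C)c(OCC=C)c1
F5 | step 5 | diastereomer of 15 with the (1S,2S,3R,4S,8S) core and the (R) side chain | C=CCOC(=O)[C@H](OC(=O)/C=C/C1=C[C@@H]2C(=O)[C@]3(OC)[C@H]1[C@@H](C(=O)O3)[C@@H]2c1ccc(OCC=C)c(OCC=C)c1)Cc1ccc(OCC=C)c(OCC=C)c1
F6 | step 9 | hemiketal allyl ester: 16 with the C2 carboxyl as its allyl ester | C=CCOC(=O)[C@H](OC(=O)/C=C/C1=C[C@H]2C(=O)[C@@](O)(OC)[C@@H]1[C@H](C(=O)OCC=C)[C@H]2c1ccc(OCC=C)c(OCC=C)c1)Cc1ccc(OCC=C)c(OCC=C)c1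
F7 | step 9 | hexa-allyl dione ester: 17 with the C2 carboxyl as its allyl ester | C=CCOC(=O)[C@H](OC(=O)/C=C/C1=C[C@H]2C(=O)C(=O)[C@@H]1[C@H](C(=O)OCC=C)[C@H]2c1ccc(OCC=C)c(OCC=C)c1)Cc1ccc(OCC=C)c(OCC=C)c1
F8 | step 10 | fully deallylated ketal lactone: 15 with all five allyl groups replaced by hydrogen | O=C(/C=C/C1=C[C@H]2C(=O)[C@@]3(OC)[C@@H]1[C@H](C(=O)O3)[C@H]2c1ccc(O)c(O)c1)O[C@H](Cc1ccc(O)c(O)c1)C(=O)O
F9 | step 10 | methyl hemiketal of the target: 18 with C8 bearing OH and OMe in place of the ketone | O=C(/C=C/C1=C[C@H]2C(=O)[C@@](O)(OC)[C@@H]1[C@H](C(=O)O)[C@H]2c1ccc(O)c(O)c1)O[C@H](Cc1ccc(O)c(O)c1)C(=O)O
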